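**Strategy.** The route rests on disconnecting the C3–H bond of the C ring and treating C2 as a mobile centre. In a 2-arylchroman-3-one the C2–H is acidic (α to C3=O, benzylic to the B ring, on the carbon bearing O1), so one stereoconvergent hydrogenation should funnel both enantiomers of a racemic tetra-O-benzyl flavan-3-one into the (2R,3R)-cis alcohol, setting C2 and C3 together. The racemic ketone needs no stereocontrol and is assembled by closing the C ring at C4–C4a through a gold α-oxo carbene generated from an aryl 1-arylpropargyl ether. Acylation and global hydrogenolysis finish the synthesis.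

Key step: step 4

Remark: the four building blocks are taken as catalogue compounds; racemates with one stereocentre are written without a stereodescriptor, racemates with two stereocentres as both enantiomers joined by a dot.

**Step 1**
Reactants: 1 3,4-bis(benzyloxy)benzaldehyde; 2 ethynylmagnesium bromide
Product: 3 rac-1-[3,4-bis(benzyloxy)phenyl]prop-2-yn-1-ol
Conditions: HC≡CMgBr (0.5 M in THF, 1.3 equiv), THF, 0 °C to rt; H2O quench
Reagents that add atoms: ethynylmagnesium bromide (2), C#C[Mg]Br
Why: Grignard 1,2-addition of an alkynyl nucleophile to an aromatic aldehyde; the carbinol centre forms racemic, which is intended because it becomes the C2 that the key step equilibrates.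

**Step 2**
Reactants: 3 rac-1-[3,4-bis(benzyloxy)phenyl]prop-2-yn-1-ol; 4 3,5-bis(benzyloxy)phenol
Product: 5 rac-1,3-bis(benzyloxy)-5-({1-[3,4-bis(benzyloxy)phenyl]prop-2-yn-1-yl}oxy)benzene
Conditions: PPh3 (1.3 equiv), DIAD (1.3 equiv), toluene, 0 °C to rt
Reagents that add atoms: none
Why: Mitsunobu etherification, in which the phenol (pKa about 9–10) should displace the oxyphosphonium of the propargylic alcohol by SN2 under non-acidic conditions that disfavour ionisation and C-alkylation of the electron-rich ring; the ether carbon (future C2) is racemic, which is immaterial.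

**Step 3**
Reactants: 5 rac-1,3-bis(benzyloxy)-5-({1-[3,4-bis(benzyloxy)phenyl]prop-2-yn-1-yl}oxy)benzene
Product: 6 rac-5,7-bis(benzyloxy)-2-[3,4-bis(benzyloxy)phenyl]chroman-3-one
Conditions: Me4tBuXPhosAuNTf2 (5 mol%), 3,5-dichloropyridine N-oxide (1.3 equiv, slow addition), DCE, rt
Reagents that add atoms: 3,5-dichloropyridine N-oxide, [O-][n+]1cc(Cl)cc(Cl)c1
Why: Gold-catalysed alkyne oxidation/carbene cyclisation as known for aryl propargyl ethers: the N-oxide adds to the internal carbon of the Au-activated terminal alkyne, N–O cleavage gives an α-oxo gold carbene at the terminal carbon (future C4), and Friedel–Crafts attack by either of the two equivalent, triply oxygen-activated ortho carbons of the A ring (far more nucleophilic than the B ring, and leading to the six-membered ring) should close the C ring at C4–C4a.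

**Step 4**
Reactants: 6 rac-5,7-bis(benzyloxy)-2-[3,4-bis(benzyloxy)phenyl]chroman-3-one
Product: 8 (2R,3R)-5,7-bis(benzyloxy)-2-[3,4-bis(benzyloxy)phenyl]chroman-3-ol, via (2R)-flavan-3-one 7 (not isolated)
Conditions: RuCl2[(S)-xylbinap][(S)-daipen] (1 mol%), KOtBu (20 mol%), H2 (8 atm), iPrOH/toluene, 25 °C, O2-free
Reagents that add atoms: none
Why: Dynamic kinetic resolution by bifunctional Ru hydrogenation: tert-butoxide reversibly removes the C2–H of 6 (α to C3=O, benzylic to the B ring, on the carbon bearing O1), so the enantiomers interconvert through the achiral C2=C3 enolate faster than the slower one is reduced, while the RuH(diphosphine)(diamine) species passes hydride to C3 and an N–H proton to the carbonyl oxygen through an outer-sphere six-membered transition state. The closest known reaction type is the Noyori DKR hydrogenation of racemic 2-alkoxy-, 2-alkyl- and 2-aryl-cycloalkanones to cis-cycloalkanols. No ring is closed; the step forms the C3–H bond and fixes both stereocentres of the C ring together. C3 (R) is controlled by the catalyst, which has to deliver hydride to the Si face of the carbonyl (O > C2 > C4), the sense expected for the (S)-diphosphine/(S)-diamine complex by analogy with 2-alkoxycyclohexanones and to be checked on a test scale, the mirror-image complex being used if the sense proves opposite; C2 (R) follows because only enantiomer 7 can place its 2-aryl group pseudo-equatorial and anti to that hydride, which should give the axial 3-OH cis to the aryl group. The step needs C2 epimerisation to outrun reduction, cis over trans delivery and ketone chemoselectivity: the triply activated C2–H secures the first, the steric bias of the 2-aryl group (the bias that bulky hydrides are known to follow on flavan-3-ones) the second, and the carbonyl-selective catalyst, inert toward benzyl ethers and arenes, the third.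

**Step 5**
Reactants: 8 (2R,3R)-5,7-bis(benzyloxy)-2-[3,4-bis(benzyloxy)phenyl]chroman-3-ol; 9 4-(benzyloxy)benzoyl chloride
Product: 10 (2R,3R)-5,7-bis(benzyloxy)-2-[3,4-bis(benzyloxy)phenyl]chroman-3-yl 4-(benzyloxy)benzoate
Conditions: Et3N (2 equiv), DMAP (0.2 equiv), CH2Cl2, 0 °C to rt
Reagents that add atoms: 4-(benzyloxy)benzoyl chloride (9), O=C(Cl)c1ccc(OCc2ccccc2)cc1
Why: DMAP-catalysed acylation of the axial secondary alcohol through the N-acylpyridinium ion, which leaves the C3–O bond and the non-acidic C2–H untouched, so both stereocentres should be retained.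

**Step 6**
Reactants: 10 (2R,3R)-5,7-bis(benzyloxy)-2-[3,4-bis(benzyloxy)phenyl]chroman-3-yl 4-(benzyloxy)benzoate
Product: 11 epicatechin 3-O-p-hydroxybenzoate, (2R,3R)-2-(3,4-dihydroxyphenyl)-5,7-dihydroxychroman-3-yl 4-hydroxybenzoate
Conditions: H2 (1 atm), 20% Pd(OH)2/C, THF/MeOH 1:1, rt, stopped at complete debenzylation
Reagents that add atoms: none
Why: Catalytic hydrogenolysis of the five benzyl aryl ethers under neutral conditions, as used for galloylated flavan-3-ols, should leave the aryl ester and the ring C2–O1 bond intact and touch no stereocentre.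

**Compound list**
1 | 3,4-bis(benzyloxy)benzaldehyde | O=Cc1ccc(OCc2ccccc2)c(OCc2ccccc2)c1 | starting material
2 | ethynylmagnesium bromide | C#C[Mg]Br | starting material
3 | rac-1-[3,4-bis(benzyloxy)phenyl]prop-2-yn-1-ol | C#CC(O)c1ccc(OCc2ccccc2)c(OCc2ccccc2)c1 | intermediate
4 | 3,5-bis(benzyloxy)phenol | Oc1cc(OCc2ccccc2)cc(OCc2ccccc2)c1 | starting material
5 | rac-1,3-bis(benzyloxy)-5-({1-[3,4-bis(benzyloxy)phenyl]prop-2-yn-1-yl}oxy)benzene | C#CC(Oc1cc(OCc2ccccc2)cc(OCc2ccccc2)c1)c1ccc(OCc2ccccc2)c(OCc2ccccc2)c1 | intermediate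
6 | rac-5,7-bis(benzyloxy)-2-[3,4-bis(benzyloxy)phenyl]chroman-3-one | O=C1Cc2c(OCc3ccccc3)cc(OCc3ccccc3)cc2OC1c1ccc(OCc2ccccc2)c(OCc2ccccc2)c1 | intermediate
7 | (2R)-5,7-bis(benzyloxy)-2-[3,4-bis(benzyloxy)phenyl]chroman-3-one (the enantiomer of 6 that is reduced, regenerated from its antipode through the enolate) | O=C1Cc2c(OCc3ccccc3)cc(OCc3ccccc3)cc2O[C@@H]1c1ccc(OCc2ccccc2)c(OCc2ccccc2)c1 | intermediate
8 | (2R,3R)-5,7-bis(benzyloxy)-2-[3,4-bis(benzyloxy)phenyl]chroman-3-ol | O[C@@H]1Cc2c(OCc3ccccc3)cc(OCc3ccccc3)cc2O[C@@H]1c1ccc(OCc2ccccc2)c(OCc2ccccc2)c1 | intermediate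
9 | 4-(benzyloxy)benzoyl chloride | O=C(Cl)c1ccc(OCc2ccccc2)cc1 | starting material
10 | (2R,3R)-5,7-bis(benzyloxy)-2-[3,4-bis(benzyloxy)phenyl]chroman-3-yl 4-(benzyloxy)benzoate | O=C(O[C@@H]1Cc2c(OCc3ccccc3)cc(OCc3ccccc3)cc2O[C@@H]1c1ccc(OCc2ccccc2)c(OCc2ccccc2)c1)c1ccc(OCc2ccccc2)cc1 | intermediate
11 | epicatechin 3-O-p-hydroxybenzoate | O=C(O[C@@H]1Cc2c(O)cc(O)cc2O[C@@H]1c1ccc(O)c(O)c1)c1ccc(O)cc1 | target

**Total step count:** 6. **Longest linear sequence:** 6 steps (1 to 11).

**Steps most likely to fail**

1. Step 4. C2 epimerisation may be slower than reduction of the mismatched enantiomer, facial discrimination may be weak for a ketone flanked by two sp3 carbons, or the enolate may self-condense under the basic conditions; any of these would erode ee or dr. The fallback sets out from 6 and replaces dynamic funnelling by substrate control plus classical resolution. L-Selectride (THF, −78 °C) should deliver hydride anti to the 2-aryl group and give rac-cis-5,7-bis(benzyloxy)-2-[3,4-bis(benzyloxy)phenyl]chroman-3-ol F1. Esterification with (S)-2-methoxy-2-phenylacetic acid (DCC, DMAP, CH2Cl2) should give two diastereomers, (2R,3R)-5,7-bis(benzyloxy)-2-[3,4-bis(benzyloxy)phenyl]chroman-3-yl (S)-2-methoxy-2-phenylacetate F2 and its (2S,3S)-chromanyl diastereomer F3, to be separated by chromatography or crystallisation, F3 being discarded. Saponification of F2 (LiOH, THF/MeOH/H2O) returns to the route at 8.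

2. Step 3. Gold-catalysed 6-endo hydroarylation of the very electron-rich A ring, ionisation of the doubly activated propargylic C–O bond, or a second oxidation of the carbene may outrun the carbene cyclisation. The fallback sets out from 5 and makes the competing manifold the route. Thermal propargyl Claisen rearrangement (PhNEt2, 190 °C; [3,3] shift, enolisation, 1,5-H shift, oxa-6π closure) should give rac-5,7-bis(benzyloxy)-2-[3,4-bis(benzyloxy)phenyl]-2H-chromene F4. Hydroboration–oxidation (BH3·SMe2, THF; NaOH/H2O2), with boron at C3 as for styrenes and anti to the 2-aryl group, should give rac-trans-5,7-bis(benzyloxy)-2-[3,4-bis(benzyloxy)phenyl]chroman-3-ol F5. Dess–Martin oxidation comes back to the route at 6, where the stereochemistry of F5 no longer matters.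

3. Step 2. The oxyphosphonium of the electron-rich benzylic propargylic alcohol may ionise, leading to C-alkylation of the phloroglucinol-type ring or to allene formation instead of O-alkylation. The fallback sets out from 3 and switches from SN2 displacement to copper-allenylidene propargylic substitution. Acetylation (Ac2O, Et3N, DMAP) should give rac-1-[3,4-bis(benzyloxy)phenyl]prop-2-yn-1-yl acetate F6. Treatment with phenol 4 under CuCl2 (cat.), DBU, MeCN, 0 °C, where the phenoxide should attack the γ-carbon of the copper allenylidene through oxygen, comes back to the route at 5.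

**Further compounds**
F1 | step 4 | rac-cis-5,7-bis(benzyloxy)-2-[3,4-bis(benzyloxy)phenyl]chroman-3-ol | O[C@@H]1Cc2c(OCc3ccccc3)cc(OCc3ccccc3)cc2O[C@@H]1c1ccc(OCc2ccccc2)c(OCc2ccccc2)c1.O[C@H]1Cc2c(OCc3ccccc3)cc(OCc3ccccc3)cc2O[C@H]1c1ccc(OCc2ccccc2)c(OCc2ccccc2)c1
F2 | step 4 | (2R,3R)-5,7-bis(benzyloxy)-2-[3,4-bis(benzyloxy)phenyl]chroman-3-yl (S)-2-methoxy-2-phenylacetate | CO[C@H](C(=O)O[C@@H]1Cc2c(OCc3ccccc3)cc(OCc3ccccc3)cc2O[C@@H]1c1ccc(OCc2ccccc2)c(OCc2ccccc2)c1)c1ccccc1
F3 | step 4 | (2S,3S)-5,7-bis(benzyloxy)-2-[3,4-bis(benzyloxy)phenyl]chroman-3-yl (S)-2-methoxy-2-phenylacetate | CO[C@H](C(=O)O[C@H]1Cc2c(OCc3ccccc3)cc(OCc3ccccc3)cc2O[C@H]1c1ccc(OCc2ccccc2)c(OCc2ccccc2)c1)c1ccccc1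
F4 | step 3 | rac-5,7-bis(benzyloxy)-2-[3,4-bis(benzyloxy)phenyl]-2H-chromene | C1=Cc2c(OCc3ccccc3)cc(OCc3ccccc3)cc2OC1c1ccc(OCc2ccccc2)c(OCc2ccccc2)c1
F5 | step 3 | rac-trans-5,7-bis(benzyloxy)-2-[3,4-bis(benzyloxy)phenyl]chroman-3-ol | O[C@H]1Cc2c(OCc3ccccc3)cc(OCc3ccccc3)cc2O[C@@H]1c1ccc(OCc2ccccc2)c(OCc2ccccc2)c1.O[C@@H]1Cc2c(OCc3ccccc3)cc(OCc3ccccc3)cc2O[C@H]1c1ccc(OCc2ccccc2)c(OCc2ccccc2)c1
F6 | step 2 | rac-1-[3,4-bis(benzyloxy)phenyl]prop-2-yn-1-yl acetate | C#CC(OC(C)=O)c1ccc(OCc2ccccc2)c(OCc2ccccc2)c1
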